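Ring B (C6–C11) is cut at C6–C7 and C8–C9. C6, a quaternary carbon flanked by C1 and C5, is read as a malonate carbon, C7–C8 as a vinylphosphonium salt and C9–C11 with the C9 methyl as methyl vinyl ketone. One Michael/Michael/Wittig operation joins the three to an achiral 4,4-dicarboxy-1-methylcyclohexene whose alkene lies where C8–Br and C9–Cl are needed. A desymmetrising bromolactonisation sets C8/C9; one carboxyl carbon becomes C1, the other leaves as CO2, and the C6 enol of the resulting ketone closes ring A (C5–C6) onto a bromonium ion from an enantioenriched bromochloride. Methylenation and allylic oxidation finish.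

Key step: step 1

Remark (numbering): C1–C11 are the spiro[5.5]undecane locants of the target, (2R,4R,6S,8S,9S)-4,8-dibromo-9-chloro-5,5,9-trimethyl-1-methylidenespiro[5.5]undecan-2-ol: C1 = C(=CH2), C2 = CHOH, C4 = CHBr, C5 = CMe2, C6 = spiro carbon, C7 = CH2, C8 = CHBr, C9 = C(Me)Cl; ring A = C1–C6, ring B = C6–C11.

Remark (assumption): the sense of induction of the catalytic asymmetric halogenation in step 3 is taken as drawn; if found opposite, the pseudo-enantiomeric catalyst (DHQ)2PHAL is used. In step 5 the sense is to be established on the first run.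

Step 1
Reactants: 1 dimethyl malonate; 2 vinyltriphenylphosphonium bromide; 3 methyl vinyl ketone
Product: 6 dimethyl 4-methylcyclohex-3-ene-1,1-dicarboxylate, via phosphonium malonate betaine 4 (not isolated), via keto ylide 5 (not isolated)
Conditions: NaH, THF, 0 °C; 2, DMSO, rt; 3, 0 °C to rt; then 65 °C
Reagents that add atoms: none
Why: Sodiomalonate adds to the vinylphosphonium salt (C6–C7) and the ylide first formed is quenched by the remaining malonate C–H to give zwitterion 4, which adds to methyl vinyl ketone (C6–C11); the methyl ketone enolate so formed is more basic than a phosphorus ylide, so proton transfer gives keto ylide 5, whose intramolecular Wittig reaction forms C8=C9. The closest known reaction is the annulation of (3-oxobutyl)malonates with vinyltriphenylphosphonium bromide (Schweizer reagent), run here as a three-component Michael/Michael/Wittig cascade. Ring B closes as a six-membered ring by attack of the ylide carbon C8 on the ketone carbon C9 (6-exo-trig addition to the carbonyl, then oxaphosphetane collapse), which puts the trisubstituted alkene exactly where the Br/Cl pair is needed. No stereocenter is formed: the product is achiral with two enantiotopic carboxyl groups, as the later desymmetrisation requires. The selectivity needed is a single addition of each acceptor and olefination rather than Claisen or aldol closure; the cationic acceptor is added first because zwitterion 4 resists a second phosphonium addition, each proton transfer moves the charge to the more acidic site, and only the ylide has a ketone within reach of a six-membered ring.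

Step 2
Reactants: 6 dimethyl 4-methylcyclohex-3-ene-1,1-dicarboxylate
Product: 7 4-methylcyclohex-3-ene-1,1-dicarboxylic acid
Conditions: KOH, MeOH/H2O, 60 °C; then aq. HCl, 0 °C
Reagents that add atoms: potassium hydroxide, [K+].[OH-]
Why: Saponification of the two geminal esters (ester hydrolysis) should proceed below the decarboxylation range of the malonic acid and creates no stereocenter.

Step 3
Reactants: 7 4-methylcyclohex-3-ene-1,1-dicarboxylic acid
Product: 8 (1S,4R,6S)-6-bromo-1-methyl-3-oxo-2-oxabicyclo[2.2.2]octane-4-carboxylic acid (Br anti to the lactone oxygen)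
Conditions: NBS, (DHQD)2PHAL (hydroquinidine 1,4-phthalazinediyl diether, 10 mol %), CHCl3/toluene, −40 °C
Reagents that add atoms: N-bromosuccinimide, O=C1CCC(=O)N1Br
Why: In this catalytic enantioselective, desymmetrising bromolactonisation the chiral Lewis base should deliver bromenium to one enantiotopic alkene face while the carboxyl group on the opposite face opens the bromonium ion at the tertiary carbon (Markovnikov, anti), so that lactone C1 and C6 (later C9 and C8) are set together by the catalyst and the anti addition, and C4 becomes stereogenic as a consequence.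

Step 4
Reactants: 8 (1S,4R,6S)-6-bromo-1-methyl-3-oxo-2-oxabicyclo[2.2.2]octane-4-carboxylic acid
Product: 10 (1S,4R,6S)-4-acetyl-6-bromo-1-methyl-2-oxabicyclo[2.2.2]octan-3-one, via acid chloride 9 (not isolated)
Conditions: (COCl)2, DMF (cat.), CH2Cl2, 0 °C to rt; then MeMgBr, Fe(acac)3 (3 mol %), THF, −78 °C
Reagents that add atoms: methylmagnesium bromide, C[Mg]Br
Why: The only free carboxyl group is converted into its chloride, which should acylate the Grignard reagent under iron catalysis (iron-catalysed ketone synthesis from acid chlorides) fast enough at −78 °C to spare the lactone and the secondary bromide; no stereocenter is touched, and the acetyl carbon is the future C1.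

Step 5
Reactants: 11 3-methylbut-2-en-1-ol (prenol)
Product: 12 (2R)-2-bromo-3-chloro-3-methylbutan-1-ol
Conditions: NBS, ClTi(OiPr)3, 2-[(3,5-di-tert-butyl-2-hydroxybenzylidene)amino]-3,3-dimethyl-1,1-diphenylbutan-1-ol (Schiff-base ligand, 20 mol %, enantiomer giving (2R)-12), hexanes, −20 °C
Reagents that add atoms: N-bromosuccinimide, O=C1CCC(=O)N1Br; chlorotitanium triisopropoxide, CC(C)O[Ti](Cl)(OC(C)C)OC(C)C
Why: Titanium/Schiff-base-catalysed enantioselective bromochlorination of the allylic alcohol should place bromine at C2 and deliver chloride from titanium to the tertiary carbon anti to the bromonium ion, so the C2 stereocenter (later C4) is set by the ligand.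

Step 6
Reactants: 12 (2R)-2-bromo-3-chloro-3-methylbutan-1-ol
Product: 13 (2R)-2-bromo-3-chloro-3-methylbutyl trifluoromethanesulfonate
Conditions: Tf2O, 2,6-lutidine, CH2Cl2, −78 °C
Reagents that add atoms: trifluoromethanesulfonic anhydride, O=S(=O)(OS(=O)(=O)C(F)(F)F)C(F)(F)F
Why: O-Sulfonylation of the primary alcohol (triflate formation) gives an electrophile reactive enough for SN2 to outrun elimination in step 7 and leaves the stereocenter untouched.

Step 7
Reactants: 10 (1S,4R,6S)-4-acetyl-6-bromo-1-methyl-2-oxabicyclo[2.2.2]octan-3-one; 13 (2R)-2-bromo-3-chloro-3-methylbutyl trifluoromethanesulfonate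
Product: 15 (1S,4R,6S)-6-bromo-4-[(4R)-4-bromo-5-chloro-5-methylhexanoyl]-1-methyl-2-oxabicyclo[2.2.2]octan-3-one, via lithium enolate 14 (not isolated)
Conditions: LiN(iPr)2 (LDA), THF, −78 °C; then 13, −78 to −30 °C
Reagents that add atoms: none
Why: The acetyl methyl is the only enolisable position of 10 (C4 is quaternary), so LDA should give one lithium enolate, which is C-alkylated by the primary triflate (SN2 enolate alkylation, forming C2–C3) without touching any stereocenter.

Step 8
Reactants: 15 (1S,4R,6S)-6-bromo-4-[(4R)-4-bromo-5-chloro-5-methylhexanoyl]-1-methyl-2-oxabicyclo[2.2.2]octan-3-one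
Product: 17 (4R)-4-bromo-1-[(1R,3S,4S)-3-bromo-4-chloro-4-methylcyclohexyl]-5-chloro-5-methylhexan-1-one, via β-keto acid 16 (not isolated)
Conditions: HCl (4 M in 1,4-dioxane), CH2Cl2, 0 °C to rt; then 50 °C
Reagents that add atoms: hydrogen chloride, Cl
Why: HCl should cleave the tertiary alkyl–oxygen bond of the lactone with anchimeric help of the anti bromine, chloride opening the bromonium ion at the tertiary carbon so that Cl replaces O with overall retention (trans-bromochloride, C8/C9 of the target), after which β-keto acid 16 decarboxylates (tertiary ester acidolysis, then β-keto acid decarboxylation); the cyclohexane C1 epimers are immaterial because this centre is enolised in step 9.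

Step 9
Reactants: 17 (4R)-4-bromo-1-[(1R,3S,4S)-3-bromo-4-chloro-4-methylcyclohexyl]-5-chloro-5-methylhexan-1-one
Product: 18 (4R,6R,8S,9S)-4,8-dibromo-9-chloro-5,5,9-trimethylspiro[5.5]undecan-1-one
Conditions: (CF3)2CHOH (HFIP), 40 °C
Reagents that add atoms: none
Why: HFIP should ionise the acyclic tertiary chloride, assisted by the vicinal bromine, to a configurationally defined bromonium ion that is captured at C5 by the C6 enol of the ketone through a chair with C4–Br equatorial (solvolytic bromonium-initiated cation–enol cyclisation); because the E and Z enols interconvert through the ketone, C6 is decided by equatorial C–C bond formation on ring B cis to the equatorial C8–Br (conformer with C9–Me axial), while C4 keeps the configuration of 13.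

Step 10
Reactants: 18 (4R,6R,8S,9S)-4,8-dibromo-9-chloro-5,5,9-trimethylspiro[5.5]undecan-1-one
Product: 19 (4R,6S,8S,9S)-4,8-dibromo-9-chloro-5,5,9-trimethyl-1-methylidenespiro[5.5]undecane
Conditions: Cp2TiMe2, toluene, 65 °C, dark
Reagents that add atoms: dimethyltitanocene, C[Ti](C)(C1C=CC=C1)C1C=CC=C1
Why: The titanium methylidene formed thermally from Cp2TiMe2 should methylenate the hindered, enolisable ketone under non-basic conditions (Petasis olefination), so the tertiary chloride and both secondary bromides survive and no stereocenter is affected.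

Step 11
Reactants: 19 (4R,6S,8S,9S)-4,8-dibromo-9-chloro-5,5,9-trimethyl-1-methylidenespiro[5.5]undecane
Product: 20 (2R,4R,6S,8S,9S)-4,8-dibromo-9-chloro-5,5,9-trimethyl-1-methylidenespiro[5.5]undecan-2-ol (target)
Conditions: SeO2 (cat.), t-BuOOH, CH2Cl2, 0 °C to rt
Reagents that add atoms: tert-butyl hydroperoxide (terminal oxidant), CC(C)(C)OO; selenium dioxide (oxygen carrier), O=[Se]=O
Why: SeO2 allylic oxidation (ene reaction, then [2,3]-sigmatropic shift) can only engage C2 because C6 is quaternary, and oxygen should be delivered pseudo-axially to C2 on the half-chair that keeps C4–Br equatorial, i.e. trans to that bromine, giving the axial (2R) alcohol with the exocyclic alkene restored.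

Compound list
1 | dimethyl malonate | COC(=O)CC(=O)OC | starting material
2 | vinyltriphenylphosphonium bromide | C=C[P+](c1ccccc1)(c1ccccc1)c1ccccc1.[Br-] | starting material
3 | methyl vinyl ketone (but-3-en-2-one) | CC(=O)C=C | starting material
4 | dimethyl 2-[2-(triphenylphosphonio)ethyl]propanedioate carbanion (zwitterion) | COC(=O)[C-](CC[P+](c1ccccc1)(c1ccccc1)c1ccccc1)C(=O)OC | intermediate
5 | dimethyl 2-(3-oxobutyl)-2-[2-(triphenylphosphoranylidene)ethyl]propanedioate | COC(=O)C(CCC(C)=O)(CC=P(c1ccccc1)(c1ccccc1)c1ccccc1)C(=O)OC | intermediate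
6 | dimethyl 4-methylcyclohex-3-ene-1,1-dicarboxylate | COC(=O)C1(CC=C(C)CC1)C(=O)OC | intermediate
7 | 4-methylcyclohex-3-ene-1,1-dicarboxylic acid | CC1=CCC(CC1)(C(=O)O)C(=O)O | intermediate
8 | (1S,4R,6S)-6-bromo-1-methyl-3-oxo-2-oxabicyclo[2.2.2]octane-4-carboxylic acid | C[C@]12CC[C@](C(=O)O)(C[C@@H]1Br)C(=O)O2 | intermediate
9 | (1S,4S,6S)-6-bromo-1-methyl-3-oxo-2-oxabicyclo[2.2.2]octane-4-carbonyl chloride | C[C@]12CC[C@](C(=O)Cl)(C[C@@H]1Br)C(=O)O2 | intermediate
10 | (1S,4R,6S)-4-acetyl-6-bromo-1-methyl-2-oxabicyclo[2.2.2]octan-3-one | C[C@]12CC[C@](C(C)=O)(C[C@@H]1Br)C(=O)O2 | intermediate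
11 | 3-methylbut-2-en-1-ol | CC(C)=CCO | starting material
12 | (2R)-2-bromo-3-chloro-3-methylbutan-1-ol | OC[C@@H](Br)C(C)(C)Cl | intermediate
13 | (2R)-2-bromo-3-chloro-3-methylbutyl trifluoromethanesulfonate | O=S(=O)(OC[C@@H](Br)C(C)(C)Cl)C(F)(F)F | intermediate
14 | lithium 1-[(1S,4R,6S)-6-bromo-1-methyl-3-oxo-2-oxabicyclo[2.2.2]octan-4-yl]ethen-1-olate | C[C@]12CC[C@](C(=C)O[Li])(C[C@@H]1Br)C(=O)O2 | intermediate
15 | (1S,4R,6S)-6-bromo-4-[(4R)-4-bromo-5-chloro-5-methylhexanoyl]-1-methyl-2-oxabicyclo[2.2.2]octan-3-one | C[C@]12CC[C@](C(=O)CC[C@@H](Br)C(C)(C)Cl)(C[C@@H]1Br)C(=O)O2 | intermediate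
16 | (1R,3S,4S)-3-bromo-1-[(4R)-4-bromo-5-chloro-5-methylhexanoyl]-4-chloro-4-methylcyclohexane-1-carboxylic acid | O=C(CC[C@@H](Br)C(C)(C)Cl)[C@@]1(C(=O)O)CC[C@](C)(Cl)[C@@H](Br)C1 | intermediate
17 | (4R)-4-bromo-1-[(1R,3S,4S)-3-bromo-4-chloro-4-methylcyclohexyl]-5-chloro-5-methylhexan-1-one | O=C(CC[C@@H](Br)C(C)(C)Cl)[C@@H]1CC[C@](C)(Cl)[C@@H](Br)C1 | intermediate
18 | (4R,6R,8S,9S)-4,8-dibromo-9-chloro-5,5,9-trimethylspiro[5.5]undecan-1-one | O=C1CC[C@@H](Br)C(C)(C)[C@]12CC[C@](C)(Cl)[C@@H](Br)C2 | intermediate
19 | (4R,6S,8S,9S)-4,8-dibromo-9-chloro-5,5,9-trimethyl-1-methylidenespiro[5.5]undecane | C=C1CC[C@@H](Br)C(C)(C)[C@]12CC[C@](C)(Cl)[C@@H](Br)C2 | intermediate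
20 | (2R,4R,6S,8S,9S)-4,8-dibromo-9-chloro-5,5,9-trimethyl-1-methylidenespiro[5.5]undecan-2-ol | C=C1[C@H](O)C[C@@H](Br)C(C)(C)[C@]12CC[C@](C)(Cl)[C@@H](Br)C2 | target

Total step count: 11. Longest linear sequence: 9 steps (1, 2, 3, 4, 7, 8, 9, 10, 11); steps 5 and 6 prepare the side-chain fragment.

Steps most likely to fail

Step 9. The bromonium ion may be captured by the ketone oxygen or lose a proton instead of forming the C5–C6 bond, and the discrimination between the two faces of ring B at C6 may be poor. The fallback sets out from 17 and replaces the enol by an all-carbon alkene nucleophile, the type of terminator for which solvolytic bromonium spirocyclisation is established. MeMgBr with CeCl3 (THF, −78 °C) should add to the ketone to give the tertiary alcohol (5R)-5-bromo-2-[(1R,3S,4S)-3-bromo-4-chloro-4-methylcyclohexyl]-6-chloro-6-methylheptan-2-ol F1. Dehydration with the Burgess reagent should give the tetrasubstituted alkene (3S,4S)-3-bromo-1-[(5R)-5-bromo-6-chloro-6-methylheptan-2-ylidene]-4-chloro-4-methylcyclohexane F2 as an E/Z mixture. HFIP solvolysis of F2 should then close ring A, the C1 cation losing a methyl proton, and the route is rejoined at 19, step 10 being skipped. Only the geometric isomer matched to ring B leads to 19, so the other would have to be recycled by acid isomerisation.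

Step 3. Enantiofacial discrimination at the alkene may be insufficient, or the carboxyl group may attack the secondary carbon. The fallback sets out from 7: uncatalysed bromolactonisation (NBS, NaHCO3, CH2Cl2/H2O) should give 8 together with its enantiomer (1R,4S,6R)-6-bromo-1-methyl-3-oxo-2-oxabicyclo[2.2.2]octane-4-carboxylic acid F3. Classical resolution by crystallisation of the 1-phenylethylammonium salt of 8, F4 (from the enantiomer of the amine found in a two-run screen to crystallise with 8), and acidification returns the route to 8.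

Step 7. The β-bromo triflate may undergo elimination, or the enolate may be O-alkylated, instead of C-alkylation. The fallback sets out from 10: the same enolate is alkylated with prenyl bromide to (1S,4R,6S)-6-bromo-1-methyl-4-(5-methylhex-4-enoyl)-2-oxabicyclo[2.2.2]octan-3-one F5. Shi epoxidation with the L-fructose-derived ketone catalyst (Oxone, pH 10.5, 0 °C) should give the epoxide (1S,4R,6S)-6-bromo-4-{3-[(2S)-3,3-dimethyloxiran-2-yl]propanoyl}-1-methyl-2-oxabicyclo[2.2.2]octan-3-one F6. Li2NiBr4 (THF) should open it at the secondary carbon with inversion to the bromohydrin (1S,4R,6S)-6-bromo-4-[(4R)-4-bromo-5-hydroxy-5-methylhexanoyl]-1-methyl-2-oxabicyclo[2.2.2]octan-3-one F7. Under the conditions of step 8, HCl should convert the tertiary alcohol into the chloride with retention through the bromonium ion, open the lactone and decarboxylate, which returns the route to 17.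

Further compounds
F1 | step 9 | (5R)-5-bromo-2-[(1R,3S,4S)-3-bromo-4-chloro-4-methylcyclohexyl]-6-chloro-6-methylheptan-2-ol | CC(O)(CC[C@@H](Br)C(C)(C)Cl)[C@@H]1CC[C@](C)(Cl)[C@@H](Br)C1
F2 | step 9 | (3S,4S)-3-bromo-1-[(5R)-5-bromo-6-chloro-6-methylheptan-2-ylidene]-4-chloro-4-methylcyclohexane | CC(CC[C@@H](Br)C(C)(C)Cl)=C1CC[C@](C)(Cl)[C@@H](Br)C1
F3 | step 3 | (1R,4S,6R)-6-bromo-1-methyl-3-oxo-2-oxabicyclo[2.2.2]octane-4-carboxylic acid | C[C@@]12CC[C@@](C(=O)O)(C[C@H]1Br)C(=O)O2
F4 | step 3 | 1-phenylethylammonium (1S,4R,6S)-6-bromo-1-methyl-3-oxo-2-oxabicyclo[2.2.2]octane-4-carboxylate (the cation, a single enantiomer, is written and drawn without its stereodescriptor) | C[C@]12CC[C@](C(=O)[O-])(C[C@@H]1Br)C(=O)O2.CC([NH3+])c1ccccc1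
F5 | step 7 | (1S,4R,6S)-6-bromo-1-methyl-4-(5-methylhex-4-enoyl)-2-oxabicyclo[2.2.2]octan-3-one | C[C@]12CC[C@](C(=O)CCC=C(C)C)(C[C@@H]1Br)C(=O)O2
F6 | step 7 | (1S,4R,6S)-6-bromo-4-{3-[(2S)-3,3-dimethyloxiran-2-yl]propanoyl}-1-methyl-2-oxabicyclo[2.2.2]octan-3-one | C[C@]12CC[C@](C(=O)CC[C@@H]3OC3(C)C)(C[C@@H]1Br)C(=O)O2
F7 | step 7 | (1S,4R,6S)-6-bromo-4-[(4R)-4-bromo-5-hydroxy-5-methylhexanoyl]-1-methyl-2-oxabicyclo[2.2.2]octan-3-one | C[C@]12CC[C@](C(=O)CC[C@@H](Br)C(C)(C)O)(C[C@@H]1Br)C(=O)O2
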